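**Plan**
- Retrosynthesis: the 5-O-methyl group is a protecting group; C3–H comes from a C3–CO2allyl helper; ring C is then cut at O1–C8a and C3–C4, giving a ring A acid chloride (C4 on C4a, F on C8a) and a ring B hydroxy ester carrying O1–C2–C3.
- Forward: the pyran ring on ring B is closed first (oxa-6π), then the arylacetate chain (C3 with the helper ester) is attached and C2 is added by hydroxymethylation; ring A is brought in as 2-fluoro-4,6-dimethoxybenzoyl chloride; ring C is formed last, when the two halves are joined.
- Enabling feature: the C4 carbonyl sits on C4a, ortho to C8a, while the ring A oxygens on C5 and C7 are meta to C8a. A fluorine on C8a is therefore open to addition–elimination, so C4/C8a is a 1,3-bis-electrophile. C3 (benzylic to ring B, α to the helper ester) and O1 form the matching 1,3-bis-nucleophile.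
- Stereochemistry: C3 is the only stereocenter. It is quaternary and racemic after the annulation, and is set afterwards by a Pd-catalysed decarboxylative asymmetric protonation that sends both enantiomers through one enolate and removes the helper. The final deprotection is non-basic.

Key step: step 8

Assumption: the sense of induction of the decarboxylative protonation is not derived here; the (R)-ligand is written, and its mirror image is to be used if the product should prove to be the (3R) antipode.

**Step 1**
Reactants: 1 4-bromo-3-methoxyphenol; 2 3-methylbut-2-enal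
Product: 4 6-bromo-7-methoxy-2,2-dimethyl-2H-chromene, via ortho-quinone methide 3 (not isolated)
Conditions: PhB(OH)2 (1 equiv), AcOH (cat.), toluene, reflux (Dean–Stark)
Reagents that add atoms: none
Why: Boronic acid-templated ortho-condensation of the phenol with the enal gives ortho-quinone methide 3, which closes by oxa-6π electrocyclization; the ring carbon para to the methoxy group should react rather than the flanked carbon between the two oxygens, as in the same chromenylation of 3-methoxyphenol, and no stereocenter is formed.

**Step 2**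
Reactants: 4 6-bromo-7-methoxy-2,2-dimethyl-2H-chromene; 5 (2-ethoxy-2-oxoethyl)zinc bromide (commercial THF solution, or made beforehand from ethyl bromoacetate and zinc)
Product: 6 ethyl 2-(7-methoxy-2,2-dimethyl-2H-chromen-6-yl)acetate
Conditions: Pd2(dba)3 (1 mol %), XPhos (4 mol %), THF, 50 °C
Reagents that add atoms: none
Why: Negishi-type α-arylation of an ester with a Reformatsky reagent (oxidative addition of zerovalent palladium to the aryl bromide, transmetalation of the zinc enolate, reductive elimination), whose near-neutral conditions leave the chromene double bond untouched.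

**Step 3**
Reactants: 6 ethyl 2-(7-methoxy-2,2-dimethyl-2H-chromen-6-yl)acetate
Product: 7 allyl 2-(7-methoxy-2,2-dimethyl-2H-chromen-6-yl)acetate
Conditions: Ti(OiPr)4 (10 mol %), allyl alcohol (solvent), 95 °C
Reagents that add atoms: allyl alcohol, C=CCO
Why: Titanium alkoxide-catalysed transesterification, driven by the excess of allyl alcohol and loss of ethanol, installs the allyl ester needed in step 9 without acid or strong base.

**Step 4**
Reactants: 7 allyl 2-(7-methoxy-2,2-dimethyl-2H-chromen-6-yl)acetate
Product: 8 allyl 3-hydroxy-2-(7-methoxy-2,2-dimethyl-2H-chromen-6-yl)propanoate (racemic)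
Conditions: (CH2O)n (1.1 equiv), K2CO3 (10 mol %), DMSO, rt
Reagents that add atoms: formaldehyde (as paraformaldehyde), C=O
Why: Base-catalysed aldol addition of the arylacetate enolate to formaldehyde (tropic ester type hydroxymethylation) should stop at the mono-adduct with one equivalent of formaldehyde and weak base; the new stereocenter is formed racemic and needs no control because it is made planar again in step 9.

**Step 5**
Reactants: 8 allyl 3-hydroxy-2-(7-methoxy-2,2-dimethyl-2H-chromen-6-yl)propanoate (racemic)
Product: 9 allyl 3-[(tert-butyldimethylsilyl)oxy]-2-(7-methoxy-2,2-dimethyl-2H-chromen-6-yl)propanoate (racemic)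
Conditions: TBSCl (1.2 equiv), imidazole (2 equiv), CH2Cl2, rt
Reagents that add atoms: tert-butyldimethylsilyl chloride, CC(C)(C)[Si](C)(C)Cl
Why: Standard silylation of a primary alcohol; the silyl ether blocks O-acylation in step 8 and then serves there as a fluoride-released alkoxide.

**Step 6**
Reactants: 10 2,6-difluoro-4-methoxybenzoic acid
Product: 11 2-fluoro-4,6-dimethoxybenzoic acid
Conditions: NaOMe (2.5 equiv), DMSO, 80 °C; then aq. HCl
Reagents that add atoms: sodium methoxide, [Na+].[O-]C
Why: Nucleophilic aromatic substitution (addition–elimination) of one of the two equivalent ortho-fluorines of the carboxylate by methoxide, the methoxy group that enters slowing a second substitution.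

**Step 7**
Reactants: 11 2-fluoro-4,6-dimethoxybenzoic acid
Product: 12 2-fluoro-4,6-dimethoxybenzoyl chloride
Conditions: (COCl)2 (1.3 equiv), DMF (cat.), CH2Cl2, 0 °C to rt; evaporate, use crude
Reagents that add atoms: oxalyl chloride, ClC(=O)C(=O)Cl
Why: Acid chloride formation through the chloroiminium species generated from DMF and oxalyl chloride, with only gaseous by-products.

**Step 8**
Reactants: 9 allyl 3-[(tert-butyldimethylsilyl)oxy]-2-(7-methoxy-2,2-dimethyl-2H-chromen-6-yl)propanoate (racemic); 12 2-fluoro-4,6-dimethoxybenzoyl chloride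
Product: 15 allyl 5,7-dimethoxy-3-(7-methoxy-2,2-dimethyl-2H-chromen-6-yl)-4-oxochromane-3-carboxylate (racemic), via C-acylated silyl ether 13 (not isolated), via tetrabutylammonium alkoxide 14 (not isolated)
Conditions: NaN(SiMe3)2 (1.05 equiv), THF, −78 °C; add 12 (1.1 equiv), −78 to −40 °C; then Bu4N[Ph3SiF2] (20 mol %), −40 °C to rt
Reagents that add atoms: none
Why: NaN(SiMe3)2 removes the C3 proton of 9 (benzylic to ring B and α to the helper ester), and the enolate attacks the acid chloride carbon C4 of 12 to give 13 (Claisen-type C-acylation); fluoride then takes off the silyl group, and the alkoxide O1 of 14 adds to C8a and expels fluoride through a Meisenheimer adduct stabilized by the ortho C4 carbonyl, the released fluoride carrying the chain on. The closest known reaction types are the Grohe-type cycloaracylation (C-aroylation followed by intramolecular SNAr of 2-fluorobenzoyl chlorides with 1,3-bis-nucleophiles) and the fluoride-catalysed SNAr of silyl ethers with aryl fluorides. Ring C, the only ring formed, closes as a six-membered ring by intramolecular addition–elimination at C8a. C3 becomes quaternary and is formed racemic on purpose, since step 9 converts both enantiomers into one enolate. The step needs C- over O-acylation (sodium enolate, acid chloride, low temperature, hydroxyl masked as silyl ether) and displacement of fluorine in preference to the ortho methoxy group (fluoride is by far the better leaving group in addition–elimination, and the oxygens on C5 and C7 are meta to C8a and do not deactivate it). Ring closure must also outrun loss of formaldehyde from 14, which is helped because the quaternary C3 carries no proton (no elimination or epimerization) and the retro-aldol is reversible.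

**Step 9**
Reactants: 15 allyl 5,7-dimethoxy-3-(7-methoxy-2,2-dimethyl-2H-chromen-6-yl)-4-oxochromane-3-carboxylate (racemic)
Product: 16 (3S)-5,7-dimethoxy-3-(7-methoxy-2,2-dimethyl-2H-chromen-6-yl)chroman-4-one
Conditions: Pd2(dba)3 (5 mol %), (R)-(CF3)3-t-Bu-PHOX (12.5 mol %), Meldrum's acid (2.5 equiv), THF, 5 °C to rt
Reagents that add atoms: none
Why: Pd-catalysed decarboxylative asymmetric protonation, in which zerovalent palladium ionizes the allyl ester of either enantiomer of 15, loss of CO2 gives one common planar enolate held in the chiral Pd–PHOX environment, and Meldrum's acid delivers the proton to one face of C3 while its anion takes up the allyl group; this protonation is known to work best for isoflavanones whose 3-aryl group carries an ortho substituent, as the 2'-methoxy group does here, and the weakly acidic medium should keep the new α-aryl ketone stereocenter from enolizing.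

**Step 10**
Reactants: 16 (3S)-5,7-dimethoxy-3-(7-methoxy-2,2-dimethyl-2H-chromen-6-yl)chroman-4-one
Product: 17 (3S)-5-hydroxy-7-methoxy-3-(7-methoxy-2,2-dimethyl-2H-chromen-6-yl)chroman-4-one (CNP0310096.1)
Conditions: BCl3 (2 equiv, 1 M in CH2Cl2), CH2Cl2, −78 °C; then pH 7 buffer, −78 °C to rt
Reagents that add atoms: none
Why: Chelation-controlled aryl methyl ether cleavage, in which BCl3 binds between the C4 carbonyl and the peri 5-methoxy oxygen and chloride removes only that methyl group, leaving the 7-methoxy and ring B methoxy groups; at −78 °C and without base the C3 stereocenter should not enolize and the chromene should survive.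

**Compound list**
1 | 4-bromo-3-methoxyphenol | COc1cc(O)ccc1Br | starting material
2 | 3-methylbut-2-enal | CC(C)=CC=O | starting material
3 | 4-bromo-3-methoxy-6-(3-methylbut-2-enylidene)cyclohexa-2,4-dien-1-one (ortho-quinone methide, not isolated) | COC1=CC(=O)C(=CC=C(C)C)C=C1Br | intermediate
4 | 6-bromo-7-methoxy-2,2-dimethyl-2H-chromene | COc1cc2c(cc1Br)C=CC(C)(C)O2 | intermediate
5 | (2-ethoxy-2-oxoethyl)zinc bromide | CCOC(=O)C[Zn]Br | starting material
6 | ethyl 2-(7-methoxy-2,2-dimethyl-2H-chromen-6-yl)acetate | CCOC(=O)Cc1cc2c(cc1OC)OC(C)(C)C=C2 | intermediate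
7 | allyl 2-(7-methoxy-2,2-dimethyl-2H-chromen-6-yl)acetate | C=CCOC(=O)Cc1cc2c(cc1OC)OC(C)(C)C=C2 | intermediate
8 | allyl 3-hydroxy-2-(7-methoxy-2,2-dimethyl-2H-chromen-6-yl)propanoate (racemic) | C=CCOC(=O)C(CO)c1cc2c(cc1OC)OC(C)(C)C=C2 | intermediate
9 | allyl 3-[(tert-butyldimethylsilyl)oxy]-2-(7-methoxy-2,2-dimethyl-2H-chromen-6-yl)propanoate (racemic) | C=CCOC(=O)C(CO[Si](C)(C)C(C)(C)C)c1cc2c(cc1OC)OC(C)(C)C=C2 | intermediate
10 | 2,6-difluoro-4-methoxybenzoic acid | COc1cc(F)c(C(=O)O)c(F)c1 | starting material
11 | 2-fluoro-4,6-dimethoxybenzoic acid | COc1cc(F)c(C(=O)O)c(OC)c1 | intermediate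
12 | 2-fluoro-4,6-dimethoxybenzoyl chloride | COc1cc(F)c(C(Cl)=O)c(OC)c1 | intermediate
13 | allyl 2-{[(tert-butyldimethylsilyl)oxy]methyl}-3-(2-fluoro-4,6-dimethoxyphenyl)-2-(7-methoxy-2,2-dimethyl-2H-chromen-6-yl)-3-oxopropanoate (racemic, not isolated) | C=CCOC(=O)C(CO[Si](C)(C)C(C)(C)C)(C(=O)c1c(F)cc(OC)cc1OC)c1cc2c(cc1OC)OC(C)(C)C=C2 | intermediate
14 | tetrabutylammonium alkoxide of allyl 3-(2-fluoro-4,6-dimethoxyphenyl)-2-(hydroxymethyl)-2-(7-methoxy-2,2-dimethyl-2H-chromen-6-yl)-3-oxopropanoate (racemic, not isolated) | CCCC[N+](CCCC)(CCCC)CCCC.[O-]CC(C(=O)OCC=C)(C(=O)c1c(F)cc(OC)cc1OC)c1cc2c(cc1OC)OC(C)(C)C=C2 | intermediate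
15 | allyl 5,7-dimethoxy-3-(7-methoxy-2,2-dimethyl-2H-chromen-6-yl)-4-oxochromane-3-carboxylate (racemic) | C=CCOC(=O)C1(c2cc3c(cc2OC)OC(C)(C)C=C3)COc2cc(OC)cc(OC)c2C1=O | intermediate
16 | (3S)-5,7-dimethoxy-3-(7-methoxy-2,2-dimethyl-2H-chromen-6-yl)chroman-4-one | COc1cc(OC)c2c(c1)OC[C@H](c1cc3c(cc1OC)OC(C)(C)C=C3)C2=O | intermediate
17 | (3S)-5-hydroxy-7-methoxy-3-(7-methoxy-2,2-dimethyl-2H-chromen-6-yl)chroman-4-one | COc1cc(O)c2c(c1)OC[C@H](c1cc3c(cc1OC)OC(C)(C)C=C3)C2=O | target

**Step count and risks**
Total: 10 steps. Longest linear sequence: 8 steps (steps 1–5, 8, 9, 10).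

Most likely to fail:

1. Step 8. The hindered, fully substituted enolate may be acylated on oxygen instead of carbon, or the freed alkoxide may lose formaldehyde by retro-aldol before the ring closes. The fallback forms the two bonds in separate events and brings in C2 last. It sets out from 7 and 12: the less hindered enolate of 7 (NaN(SiMe3)2, 2 equiv, THF, −78 °C) is C-acylated with 12 to give the enolizable β-keto ester allyl 3-(2-fluoro-4,6-dimethoxyphenyl)-2-(7-methoxy-2,2-dimethyl-2H-chromen-6-yl)-3-oxopropanoate F1. Treatment with paraformaldehyde and K2CO3 in DMF should give the aldol adduct allyl 3-(2-fluoro-4,6-dimethoxyphenyl)-2-(hydroxymethyl)-2-(7-methoxy-2,2-dimethyl-2H-chromen-6-yl)-3-oxopropanoate F2, which, kept in equilibrium by the excess of formaldehyde, closes by intramolecular SNAr. The route is rejoined at 15.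

2. Step 9. Facial selectivity in the protonation of the enolate may be poor, because the peri 5-methoxy group is an untested perturbation next to the enolate oxygen. The fallback replaces enantioselective protonation by a dynamic kinetic resolution. It sets out from 15: non-selective deallylation and decarboxylation (Pd(PPh3)4, morpholine, THF) gives racemic 5,7-dimethoxy-3-(7-methoxy-2,2-dimethyl-2H-chromen-6-yl)chroman-4-one F3. Asymmetric transfer hydrogenation with RuCl(p-cymene)[(S,S)-TsDPEN] or its mirror image (HCO2H/Et3N), with racemization of the ketone under the reaction conditions, should give the cis alcohol (3S,4S)-5,7-dimethoxy-3-(7-methoxy-2,2-dimethyl-2H-chromen-6-yl)chroman-4-ol F4. Oxidation with Dess–Martin periodinane (NaHCO3, CH2Cl2, 0 °C) returns the ketone with C3 intact, rejoining the route at 16.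

3. Step 10. The C3 configuration may erode by Lewis acid-promoted enolization of the boron-chelated ketone during or after ether cleavage. The fallback moves the demethylation to a stage with no stereocenter. It sets out from 15: BCl3 (CH2Cl2, −78 °C) gives allyl 5-hydroxy-7-methoxy-3-(7-methoxy-2,2-dimethyl-2H-chromen-6-yl)-4-oxochromane-3-carboxylate F5. The phenol is capped (TBSOTf, 2,6-lutidine) as allyl 5-[(tert-butyldimethylsilyl)oxy]-7-methoxy-3-(7-methoxy-2,2-dimethyl-2H-chromen-6-yl)-4-oxochromane-3-carboxylate F6, so that no free phenol interferes with the protonation. The conditions of step 9 then give (3S)-5-[(tert-butyldimethylsilyl)oxy]-7-methoxy-3-(7-methoxy-2,2-dimethyl-2H-chromen-6-yl)chroman-4-one F7. Buffered HF·pyridine (THF, 0 °C) removes the silyl group without base, rejoining the route at 17.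

**Further compounds**
F1 | step 8 | allyl 3-(2-fluoro-4,6-dimethoxyphenyl)-2-(7-methoxy-2,2-dimethyl-2H-chromen-6-yl)-3-oxopropanoate (racemic) | C=CCOC(=O)C(C(=O)c1c(F)cc(OC)cc1OC)c1cc2c(cc1OC)OC(C)(C)C=C2
F2 | step 8 | allyl 3-(2-fluoro-4,6-dimethoxyphenyl)-2-(hydroxymethyl)-2-(7-methoxy-2,2-dimethyl-2H-chromen-6-yl)-3-oxopropanoate (racemic) | C=CCOC(=O)C(CO)(C(=O)c1c(F)cc(OC)cc1OC)c1cc2c(cc1OC)OC(C)(C)C=C2
F3 | step 9 | 5,7-dimethoxy-3-(7-methoxy-2,2-dimethyl-2H-chromen-6-yl)chroman-4-one (racemic) | COc1cc(OC)c2c(c1)OCC(c1cc3c(cc1OC)OC(C)(C)C=C3)C2=O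
F4 | step 9 | (3S,4S)-5,7-dimethoxy-3-(7-methoxy-2,2-dimethyl-2H-chromen-6-yl)chroman-4-ol (3,4-cis) | COc1cc(OC)c2c(c1)OC[C@H](c1cc3c(cc1OC)OC(C)(C)C=C3)[C@@H]2O
F5 | step 10 | allyl 5-hydroxy-7-methoxy-3-(7-methoxy-2,2-dimethyl-2H-chromen-6-yl)-4-oxochromane-3-carboxylate (racemic) | C=CCOC(=O)C1(c2cc3c(cc2OC)OC(C)(C)C=C3)COc2cc(OC)cc(O)c2C1=O
F6 | step 10 | allyl 5-[(tert-butyldimethylsilyl)oxy]-7-methoxy-3-(7-methoxy-2,2-dimethyl-2H-chromen-6-yl)-4-oxochromane-3-carboxylate (racemic) | C=CCOC(=O)C1(c2cc3c(cc2OC)OC(C)(C)C=C3)COc2cc(OC)cc(O[Si](C)(C)C(C)(C)C)c2C1=O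
F7 | step 10 | (3S)-5-[(tert-butyldimethylsilyl)oxy]-7-methoxy-3-(7-methoxy-2,2-dimethyl-2H-chromen-6-yl)chroman-4-one | COc1cc(O[Si](C)(C)C(C)(C)C)c2c(c1)OC[C@H](c1cc3c(cc1OC)OC(C)(C)C=C3)C2=O
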